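**Retrosynthetic overview**
1. Target 27 ← triol 25 by acid methanolysis of six MOM ethers, then BBr3 cleavage of nine methyl ethers.
2. 25 ← heptamer 22 by threefold C–H oxygenation: in each of rings C, E and G the C4 hydroxyl sits between the C3 and C5 oxygens and para to the C1 ether oxygen, so every pyrogallol ring is traced back to a 3,5-bis(methoxymethoxy) ring whose C4–H lies between two MOM ethers.
3. 22 ← six diaryl ether bonds: SNAr for the ring B/ring C and ring D/ring E ethers (both inside dimer 9), Chan–Lam for the ring F/ring G ether (inside dimer 21), Ullmann for the ring A/ring B, ring C/ring D and ring E/ring F ethers; the C6 phenols of rings C and E are released from aldehydes by Baeyer–Villiger oxidation.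
4. No ring is built: the seven benzene rings are bought and joined in the order A + B/C, then D/E, then F/G.

Key step: step 13

Remarks: rings are lettered A (2,4,6-trihydroxyphenoxy end) to G, and on rings B to G the carbon C1 is the one whose ether oxygen points toward ring A; the target has no stereocentre; 4-bromo-2,6-dimethoxyphenol (8, the para-bromination product of 2,6-dimethoxyphenol) and 5-fluororesorcinol (4) are assumed to be purchased.

**Step 1**
Reactants: 1 2,4,6-trimethoxybenzaldehyde
Product: 3 2,4,6-trimethoxyphenol, via aryl formate 2 (not isolated)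
Conditions: mCPBA, CH2Cl2, 0 °C to rt; then K2CO3 (cat.), MeOH, rt
Reagents that add atoms: mCPBA O=C(OO)c1cccc(Cl)c1
Why: Baeyer–Villiger oxidation of the electron-rich aldehyde should proceed with aryl migration to the formate, which mild methanolysis cleaves to the phenol.

**Step 2**
Reactants: 4 5-fluororesorcinol
Product: 6 2-fluoro-4,6-dihydroxybenzaldehyde, via iminium chloride 5 (not isolated)
Conditions: POCl3, DMF, MeCN, 0 °C to rt; then H2O, 50 °C
Reagents that add atoms: N,N-dimethylformamide CN(C)C=O; water O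
Why: Vilsmeier–Haack formylation of a resorcinol is expected at C4, para to one hydroxyl and ortho to the other, in preference to the crowded C2 between the hydroxyls, and hydrolysis of the iminium salt releases the aldehyde.

**Step 3**
Reactants: 6 2-fluoro-4,6-dihydroxybenzaldehyde
Product: 7 2-fluoro-4,6-bis(methoxymethoxy)benzaldehyde
Conditions: NaH, MOMCl, DMF, 0 °C to rt
Reagents that add atoms: chloromethyl methyl ether COCCl
Why: O-alkylation of both sodium phenoxides (Williamson type) should be complete because NaH also breaks the hydrogen bond of the ortho-hydroxyl to the aldehyde.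

**Step 4**
Reactants: 7 2-fluoro-4,6-bis(methoxymethoxy)benzaldehyde; 8 4-bromo-2,6-dimethoxyphenol
Product: 9 2-(4-bromo-2,6-dimethoxyphenoxy)-4,6-bis(methoxymethoxy)benzaldehyde (dimer bromide; serves as rings B/C and as rings D/E)
Conditions: Cs2CO3, DMSO, 100 °C
Reagents that add atoms: none
Why: SNAr by addition–elimination should occur at the C–F carbon, whose Meisenheimer adduct is stabilised by the ortho-formyl group and which lies meta to both MOM-oxy donors, while the unactivated C–Br bond of 8 stays intact because no copper is present.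

**Step 5**
Reactants: 3 2,4,6-trimethoxyphenol; 9 dimer bromide
Product: 10 2-[2,6-dimethoxy-4-(2,4,6-trimethoxyphenoxy)phenoxy]-4,6-bis(methoxymethoxy)benzaldehyde (trimer aldehyde; rings A to C)
Conditions: CuI (cat.), picolinic acid (cat.), K3PO4, DMSO, 90 °C, Ar
Reagents that add atoms: none
Why: Ullmann diaryl ether coupling with the CuI/picolinic acid system is suited to 2,6-disubstituted phenols and electron-rich aryl bromides, and the hindered aldehyde of 9 has no enolisable hydrogen and should survive the phosphate base.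

**Step 6**
Reactants: 10 trimer aldehyde
Product: 12 2-[2,6-dimethoxy-4-(2,4,6-trimethoxyphenoxy)phenoxy]-4,6-bis(methoxymethoxy)phenol (trimer phenol; OH at C6 of ring C), via trimer formate 11 (not isolated)
Conditions: mCPBA (slight excess), CH2Cl2, 0 °C to rt; then K2CO3 (cat.), MeOH, rt
Reagents that add atoms: mCPBA O=C(OO)c1cccc(Cl)c1
Why: Baeyer–Villiger oxidation of the 2,4,6-trioxygenated benzaldehyde (aryl migration) and methanolysis of the formate should give the phenol, the MOM ethers tolerating 3-chlorobenzoic acid at this temperature.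

**Step 7**
Reactants: 12 trimer phenol; 9 dimer bromide
Product: 13 pentamer aldehyde (rings A to E; 12 arylated at the C6 oxygen of ring C by the 3,5-dimethoxy-4-[2-formyl-3,5-bis(methoxymethoxy)phenoxy]phenyl group)
Conditions: CuI (cat.), picolinic acid (cat.), K3PO4, DMSO, 100 °C, Ar
Reagents that add atoms: none
Why: Ullmann diaryl ether coupling of a phenoxide flanked by an aryloxy and a MOM-oxy group with an aryl bromide free of ortho substituents should work as in step 5.

**Step 8**
Reactants: 13 pentamer aldehyde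
Product: 15 pentamer phenol (rings A to E; OH at C6 of ring E), via pentamer formate 14 (not isolated)
Conditions: mCPBA (slight excess), CH2Cl2, 0 °C to rt; then K2CO3 (cat.), MeOH, rt
Reagents that add atoms: mCPBA O=C(OO)c1cccc(Cl)c1
Why: Baeyer–Villiger oxidation and formate methanolysis as in step 6, the only carbonyl group of 13 being the ring E aldehyde.

**Step 9**
Reactants: 16 5-bromoresorcinol
Product: 17 1-bromo-3,5-bis(methoxymethoxy)benzene
Conditions: NaH, MOMCl, DMF, 0 °C to rt
Reagents that add atoms: chloromethyl methyl ether COCCl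
Why: Williamson-type O-alkylation of both phenoxides with MOMCl.

**Step 10**
Reactants: 17 1-bromo-3,5-bis(methoxymethoxy)benzene
Product: 20 [3,5-bis(methoxymethoxy)phenyl]boronic acid, via aryllithium 18 (not isolated), via lithium aryltrimethoxyborate 19 (not isolated)
Conditions: n-BuLi, THF, −78 °C; B(OMe)3, −78 °C to rt; aq NH4Cl
Reagents that add atoms: trimethyl borate COB(OC)OC; water O
Why: Bromine–lithium exchange at −78 °C is faster than deprotonation between the MOM ethers, and borate trapping with near-neutral hydrolysis should give the boronic acid with both acetals intact.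

**Step 11**
Reactants: 8 4-bromo-2,6-dimethoxyphenol; 20 [3,5-bis(methoxymethoxy)phenyl]boronic acid
Product: 21 5-bromo-2-[3,5-bis(methoxymethoxy)phenoxy]-1,3-dimethoxybenzene (dimer bromide; rings F/G)
Conditions: Cu(OAc)2, pyridine, 4 Å MS, CH2Cl2, air, rt
Reagents that add atoms: none
Why: Chan–Lam oxidative C–O coupling of an arylboronic acid with a phenol runs at room temperature, accepts ortho,ortho-disubstituted phenols and leaves the aryl bromide of 8 untouched.

**Step 12**
Reactants: 15 pentamer phenol; 21 dimer bromide (rings F/G)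
Product: 22 protected heptamer (rings A to G; nine methyl ethers on rings A, B, D and F; six MOM ethers at C3 and C5 of rings C, E and G; C4 of rings C, E and G unsubstituted)
Conditions: CuI (cat.), picolinic acid (cat.), K3PO4, DMSO, 100 °C, Ar
Reagents that add atoms: none
Why: Ullmann diaryl ether coupling of the hindered C6 phenoxide of ring E with an unhindered, electron-rich aryl bromide, as in steps 5 and 7.

**Step 13**
Reactants: 22 protected heptamer
Product: 25 protected heptamer triol (free OH at C4 of rings C, E and G), via trilithio heptamer 23 (not isolated), via tris(trimethoxyborate) 24 (not isolated)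
Conditions: s-BuLi (about 3.6 equiv), TMEDA, THF, −78 °C; B(OMe)3, −78 to 0 °C; AcOH, 30% aq H2O2, 0 °C to rt
Reagents that add atoms: hydrogen peroxide OO
Why: s-BuLi/TMEDA should remove the C4 proton of rings C, E and G by complex-induced deprotonation, each of these hydrogens being held between two MOM ethers whose acetal oxygens chelate lithium; the three aryllithiums add to B(OMe)3 and each arylborate is oxidised by H2O2 with 1,2-shift of the aryl carbon from boron to oxygen, so the oxygen enters exactly at the metalated carbon. The closest known reaction is directed ortho-metalation of a 1,3-bis(methoxymethoxy)arene at C2 with borate quench and peroxide oxidation, here run three times in one flask on rings that are insulated from one another by the ether oxygens. No ring is closed and no stereocentre is formed. The step needs site selectivity for the three MOM/MOM-flanked hydrogens over C3–H and C5–H of ring A (between two methoxy groups), C2–H of rings C and E and C2–H/C6–H of ring G (between an aryloxy and a MOM-oxy group) and the hydrogens of rings B, D and F; it rests on the kinetic preference at −78 °C for the doubly chelated C4 sites, MOM-oxy being a stronger director than methoxy or aryloxy. Compound 22 carries no carbonyl, halide or O–H group that would consume the base, so a modest excess of s-BuLi and an excess of borate should bring all three sites to conversion.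

**Step 14**
Reactants: 25 protected heptamer triol
Product: 26 heptamer nonamethyl ether (free OH at C3, C4 and C5 of rings C, E and G)
Conditions: HCl, MeOH, rt to 40 °C, Ar
Reagents that add atoms: none
Why: Acid-catalysed acetal exchange with methanol removes the six MOM ethers as dimethoxymethane, while methyl and diaryl ethers are inert.

**Step 15**
Reactants: 26 heptamer nonamethyl ether
Product: 27 target fuhalol heptamer (CNP0292517.0)
Conditions: BBr3 (large excess), CH2Cl2, −78 °C to rt, Ar; then H2O, 0 °C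
Reagents that add atoms: none
Why: Lewis-acid ether cleavage with BBr3 proceeds through the oxygen–boron adduct and bromide attack at the methyl carbon, whereas the diaryl ether oxygens carry no sp3 carbon and should persist.

**Compound list**
1 | 2,4,6-trimethoxybenzaldehyde | COc1cc(OC)c(C=O)c(OC)c1 | starting material
2 | 2,4,6-trimethoxyphenyl formate | COc1cc(OC)c(OC=O)c(OC)c1 | intermediate (not isolated)
3 | 2,4,6-trimethoxyphenol | COc1cc(OC)c(O)c(OC)c1 | intermediate
4 | 5-fluororesorcinol | Oc1cc(O)cc(F)c1 | starting material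
5 | (2-fluoro-4,6-dihydroxybenzylidene)dimethyliminium chloride | C[N+](C)=Cc1c(O)cc(O)cc1F.[Cl-] | intermediate (not isolated)
6 | 2-fluoro-4,6-dihydroxybenzaldehyde | O=Cc1c(O)cc(O)cc1F | intermediate
7 | 2-fluoro-4,6-bis(methoxymethoxy)benzaldehyde | COCOc1cc(F)c(C=O)c(OCOC)c1 | intermediate
8 | 4-bromo-2,6-dimethoxyphenol | COc1cc(Br)cc(OC)c1O | starting material
9 | 2-(4-bromo-2,6-dimethoxyphenoxy)-4,6-bis(methoxymethoxy)benzaldehyde | COCOc1cc(Oc2c(OC)cc(Br)cc2OC)c(C=O)c(OCOC)c1 | intermediate
10 | trimer aldehyde, 2-[2,6-dimethoxy-4-(2,4,6-trimethoxyphenoxy)phenoxy]-4,6-bis(methoxymethoxy)benzaldehyde | COc1cc(OC)c(Oc2cc(OC)c(Oc3cc(OCOC)cc(OCOC)c3C=O)c(OC)c2)c(OC)c1 | intermediate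
11 | trimer formate (formate ester of 12) | COc1cc(OC)c(Oc2cc(OC)c(Oc3cc(OCOC)cc(OCOC)c3OC=O)c(OC)c2)c(OC)c1 | intermediate (not isolated)
12 | trimer phenol, 2-[2,6-dimethoxy-4-(2,4,6-trimethoxyphenoxy)phenoxy]-4,6-bis(methoxymethoxy)phenol | COc1cc(OC)c(Oc2cc(OC)c(Oc3cc(OCOC)cc(OCOC)c3O)c(OC)c2)c(OC)c1 | intermediate
13 | pentamer aldehyde (rings A to E, CHO at C6 of ring E) | COc1cc(OC)c(Oc2cc(OC)c(Oc3cc(OCOC)cc(OCOC)c3Oc3cc(OC)c(Oc4cc(OCOC)cc(OCOC)c4C=O)c(OC)c3)c(OC)c2)c(OC)c1 | intermediate
14 | pentamer formate (formate ester of 15) | COc1cc(OC)c(Oc2cc(OC)c(Oc3cc(OCOC)cc(OCOC)c3Oc3cc(OC)c(Oc4cc(OCOC)cc(OCOC)c4OC=O)c(OC)c3)c(OC)c2)c(OC)c1 | intermediate (not isolated)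
15 | pentamer phenol (rings A to E, OH at C6 of ring E) | COc1cc(OC)c(Oc2cc(OC)c(Oc3cc(OCOC)cc(OCOC)c3Oc3cc(OC)c(Oc4cc(OCOC)cc(OCOC)c4O)c(OC)c3)c(OC)c2)c(OC)c1 | intermediate
16 | 5-bromoresorcinol | Oc1cc(O)cc(Br)c1 | starting material
17 | 1-bromo-3,5-bis(methoxymethoxy)benzene | COCOc1cc(Br)cc(OCOC)c1 | intermediate
18 | [3,5-bis(methoxymethoxy)phenyl]lithium | [Li]c1cc(OCOC)cc(OCOC)c1 | intermediate (not isolated)
19 | lithium [3,5-bis(methoxymethoxy)phenyl]trimethoxyborate | [Li+].CO[B-](OC)(OC)c1cc(OCOC)cc(OCOC)c1 | intermediate (not isolated)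
20 | [3,5-bis(methoxymethoxy)phenyl]boronic acid | COCOc1cc(OCOC)cc(B(O)O)c1 | intermediate
21 | 5-bromo-2-[3,5-bis(methoxymethoxy)phenoxy]-1,3-dimethoxybenzene | COCOc1cc(OCOC)cc(Oc2c(OC)cc(Br)cc2OC)c1 | intermediate
22 | protected heptamer lacking the C4 oxygens of rings C, E and G (nine OMe, six OMOM) | COc1cc(OC)c(Oc2cc(OC)c(Oc3cc(OCOC)cc(OCOC)c3Oc3cc(OC)c(Oc4cc(OCOC)cc(OCOC)c4Oc4cc(OC)c(Oc5cc(OCOC)cc(OCOC)c5)c(OC)c4)c(OC)c3)c(OC)c2)c(OC)c1 | intermediate
23 | trilithio heptamer (Li at C4 of rings C, E and G) | COc1cc(OC)c(Oc2cc(OC)c(Oc3cc(OCOC)c([Li])c(OCOC)c3Oc3cc(OC)c(Oc4cc(OCOC)c([Li])c(OCOC)c4Oc4cc(OC)c(Oc5cc(OCOC)c([Li])c(OCOC)c5)c(OC)c4)c(OC)c3)c(OC)c2)c(OC)c1 | intermediate (not isolated)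
24 | trilithium tris(trimethoxyborate) of the heptamer (boron at C4 of rings C, E and G) | COc1cc(OC)c(Oc2cc(OC)c(Oc3cc(OCOC)c([B-](OC)(OC)OC)c(OCOC)c3Oc3cc(OC)c(Oc4cc(OCOC)c([B-](OC)(OC)OC)c(OCOC)c4Oc4cc(OC)c(Oc5cc(OCOC)c([B-](OC)(OC)OC)c(OCOC)c5)c(OC)c4)c(OC)c3)c(OC)c2)c(OC)c1.[Li+].[Li+].[Li+] | intermediate (not isolated)
25 | protected heptamer triol (OH at C4 of rings C, E and G) | COc1cc(OC)c(Oc2cc(OC)c(Oc3cc(OCOC)c(O)c(OCOC)c3Oc3cc(OC)c(Oc4cc(OCOC)c(O)c(OCOC)c4Oc4cc(OC)c(Oc5cc(OCOC)c(O)c(OCOC)c5)c(OC)c4)c(OC)c3)c(OC)c2)c(OC)c1 | intermediate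
26 | heptamer nonamethyl ether (pyrogallol rings C, E and G free) | COc1cc(OC)c(Oc2cc(OC)c(Oc3cc(O)c(O)c(O)c3Oc3cc(OC)c(Oc4cc(O)c(O)c(O)c4Oc4cc(OC)c(Oc5cc(O)c(O)c(O)c5)c(OC)c4)c(OC)c3)c(OC)c2)c(OC)c1 | intermediate
27 | CNP0292517.0, fuhalol-type heptamer | Oc1cc(O)c(Oc2cc(O)c(Oc3cc(O)c(O)c(O)c3Oc3cc(O)c(Oc4cc(O)c(O)c(O)c4Oc4cc(O)c(Oc5cc(O)c(O)c(O)c5)c(O)c4)c(O)c3)c(O)c2)c(O)c1 | target

**Step count**
Total: 15 steps. Longest linear sequence: 11 steps (4 → 6 → 7 → 9 → 10 → 12 → 13 → 15 → 22 → 25 → 26 → 27).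

**Steps most likely to fail**

Step 13. Metalation may stop short of all three sites, or stray to C3/C5 of ring A (between two methoxy groups) or to C2 of rings C and E. Either would give under- or mis-hydroxylated heptamers that are hard to separate. The fallback gives up C–H oxygenation and carries the C4 oxygens of rings C, E and G as methyl ethers from the building blocks; it sets out from 3 and 8 and comes back at 27. Purchased 5-fluoro-1,2,3-trimethoxybenzene would be formylated under Vilsmeier–Haack conditions (POCl3, DMF), with hydrolysis of iminium chloride F1, to 2-fluoro-4,5,6-trimethoxybenzaldehyde F2. SNAr of F2 with 8 (Cs2CO3, DMSO) would give 2-(4-bromo-2,6-dimethoxyphenoxy)-4,5,6-trimethoxybenzaldehyde F3. Ullmann coupling of 3 with F3 (CuI, picolinic acid, K3PO4) would give permethyl trimer aldehyde F4, and Baeyer–Villiger oxidation (mCPBA; then K2CO3, MeOH), through permethyl trimer formate F5, would give permethyl trimer phenol F6. A second Ullmann coupling with F3 would give permethyl pentamer aldehyde F7, and Baeyer–Villiger oxidation through permethyl pentamer formate F8 would give permethyl pentamer phenol F9. Chan–Lam coupling of 8 with purchased (3,4,5-trimethoxyphenyl)boronic acid would give 5-bromo-1,3-dimethoxy-2-(3,4,5-trimethoxyphenoxy)benzene F10. Ullmann coupling of F9 with F10 would give heptamer octadecamethyl ether F11, and BBr3 would cleave all eighteen methyl ethers to 27.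

Step 12. C–O bond formation at the doubly ortho-substituted phenoxide of 15 may be slow, so that reduction of the C–Br bond of 21 and oxidative decay of the electron-rich phenoxide outrun the coupling. The fallback replaces the copper coupling at the hindered oxygen by SNAr; it sets out from 15 and comes back at 22. Compound 15 would be arylated with purchased 4-fluoro-2,6-dimethoxybenzaldehyde (Cs2CO3, DMSO), the para-formyl group activating an unhindered C–F carbon, to hexamer aldehyde F12. Baeyer–Villiger oxidation (mCPBA; then K2CO3, MeOH), through hexamer formate F13, would give hexamer phenol F14. The ring F hydroxyl of F14, between two methoxy groups, would then be arylated with boronic acid 20 under Chan–Lam conditions (Cu(OAc)2, pyridine, air) to 22.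

Step 15. Cleavage of the nine methyl ethers may stay incomplete, and the pyrogallol rings may oxidise in air while the free polyphenol is isolated. The fallback sets out from 26 and comes back at 27. The quenched crude product of the BBr3 reaction would not be isolated as the free phenol but acetylated at once (Ac2O, pyridine, DMAP) to heptamer octadecaacetate F15. This peracetate should be stable to air and separable by chromatography from under-cleaved material, which carries methyl ethers in place of acetates. Acid methanolysis (HCl, MeOH, Ar) would then release 27 without exposing phenoxides to air.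

**Further compounds**
F1 | step 13 | (2-fluoro-4,5,6-trimethoxybenzylidene)dimethyliminium chloride | C[N+](C)=Cc1c(F)cc(OC)c(OC)c1OC.[Cl-]
F2 | step 13 | 2-fluoro-4,5,6-trimethoxybenzaldehyde | O=Cc1c(F)cc(OC)c(OC)c1OC
F3 | step 13 | 2-(4-bromo-2,6-dimethoxyphenoxy)-4,5,6-trimethoxybenzaldehyde | O=Cc1c(Oc2c(OC)cc(Br)cc2OC)cc(OC)c(OC)c1OC
F4 | step 13 | permethyl trimer aldehyde | COc1cc(OC)c(Oc2cc(OC)c(Oc3cc(OC)c(OC)c(OC)c3C=O)c(OC)c2)c(OC)c1
F5 | step 13 | permethyl trimer formate | COc1cc(OC)c(Oc2cc(OC)c(Oc3cc(OC)c(OC)c(OC)c3OC=O)c(OC)c2)c(OC)c1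
F6 | step 13 | permethyl trimer phenol | COc1cc(OC)c(Oc2cc(OC)c(Oc3cc(OC)c(OC)c(OC)c3O)c(OC)c2)c(OC)c1
F7 | step 13 | permethyl pentamer aldehyde | COc1cc(OC)c(Oc2cc(OC)c(Oc3cc(OC)c(OC)c(OC)c3Oc3cc(OC)c(Oc4cc(OC)c(OC)c(OC)c4C=O)c(OC)c3)c(OC)c2)c(OC)c1
F8 | step 13 | permethyl pentamer formate | COc1cc(OC)c(Oc2cc(OC)c(Oc3cc(OC)c(OC)c(OC)c3Oc3cc(OC)c(Oc4cc(OC)c(OC)c(OC)c4OC=O)c(OC)c3)c(OC)c2)c(OC)c1
F9 | step 13 | permethyl pentamer phenol | COc1cc(OC)c(Oc2cc(OC)c(Oc3cc(OC)c(OC)c(OC)c3Oc3cc(OC)c(Oc4cc(OC)c(OC)c(OC)c4O)c(OC)c3)c(OC)c2)c(OC)c1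
F10 | step 13 | 5-bromo-1,3-dimethoxy-2-(3,4,5-trimethoxyphenoxy)benzene | COc1cc(Oc2c(OC)cc(Br)cc2OC)cc(OC)c1OC
F11 | step 13 | heptamer octadecamethyl ether | COc1cc(OC)c(Oc2cc(OC)c(Oc3cc(OC)c(OC)c(OC)c3Oc3cc(OC)c(Oc4cc(OC)c(OC)c(OC)c4Oc4cc(OC)c(Oc5cc(OC)c(OC)c(OC)c5)c(OC)c4)c(OC)c3)c(OC)c2)c(OC)c1
F12 | step 12 | hexamer aldehyde (rings A to F, CHO at C4 of ring F) | COc1cc(OC)c(Oc2cc(OC)c(Oc3cc(OCOC)cc(OCOC)c3Oc3cc(OC)c(Oc4cc(OCOC)cc(OCOC)c4Oc4cc(OC)c(C=O)c(OC)c4)c(OC)c3)c(OC)c2)c(OC)c1
F13 | step 12 | hexamer formate | COc1cc(OC)c(Oc2cc(OC)c(Oc3cc(OCOC)cc(OCOC)c3Oc3cc(OC)c(Oc4cc(OCOC)cc(OCOC)c4Oc4cc(OC)c(OC=O)c(OC)c4)c(OC)c3)c(OC)c2)c(OC)c1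
F14 | step 12 | hexamer phenol (OH at C4 of ring F) | COc1cc(OC)c(Oc2cc(OC)c(Oc3cc(OCOC)cc(OCOC)c3Oc3cc(OC)c(Oc4cc(OCOC)cc(OCOC)c4Oc4cc(OC)c(O)c(OC)c4)c(OC)c3)c(OC)c2)c(OC)c1
F15 | step 15 | heptamer octadecaacetate | CC(=O)Oc1cc(OC(C)=O)c(Oc2cc(OC(C)=O)c(Oc3cc(OC(C)=O)c(OC(C)=O)c(OC(C)=O)c3Oc3cc(OC(C)=O)c(Oc4cc(OC(C)=O)c(OC(C)=O)c(OC(C)=O)c4Oc4cc(OC(C)=O)c(Oc5cc(OC(C)=O)c(OC(C)=O)c(OC(C)=O)c5)c(OC(C)=O)c4)c(OC(C)=O)c3)c(OC(C)=O)c2)c(OC(C)=O)c1
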